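**Retrosynthetic overview**

1. 28 ⇐ 27 ⇐ 26 by ester demethylation and C8′ methylenation. The strategy rests on the 2,2-dimethylcyclobutane (C1′, C9′, C10′, C11′) fused through C1′–C9′ to the nine-membered ring directly beside C8′: with C8′ as a ketone, this ring is the head-to-tail [2+2] adduct of the Z-enone C8′(=O)–C9′=C1′ of 23 and isobutylene (bonds C1′–C11′ and C9′–C10′).
2. 23 ⇐ dienone 22 by ring-closing metathesis (C9′=C1′) between a vinyl ketone on the C5′ arm and a but-3-enyl group on C4′.
3. The cyclohexene (C12, C13, C14, C15, C5′, C4′) with its quaternary C4′ ⇐ Ireland–Claisen rearrangement (C4′–C12) of the α-butenyl δ-lactone 14. 14 ⇐ dihydropyranone 11 by conjugate addition (C5′–C6′) and enolate alkylation (C4′–C3′); 11 ⇐ enal 7 by allylation, acryloylation and metathesis.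
4. 7 ⇐ aldehyde 6 ⇐ ring-C ozonolysis of (+)-podocarpic acid 1, which supplies C4, C5, C10 and the C19 carboxyl of the decalin.
5. Order of ring formation: decalin (from 1) → δ-lactone → cyclohexene → nine-membered ring → cyclobutane.

Key step: step 18

Remark: labdane numbering (C1–C20) is used for the decalin half and primed caryophyllane numbering (C1′–C11′) for the other half; the cyclohexene ring is C12–C13–C14–C15–C5′–C4′; "Lab" is the [(1S,4aR,5S,8aR)-5-methoxycarbonyl-5,8a-dimethyl-2-methylidenedecahydronaphthalen-1-yl] group (its C1 is labdane C9); it is assumed that ozone spares the electron-poor C9=C11 bond formed in step 1.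

**Step 1**
Reactants: 1 (+)-podocarpic acid
Product: 3 8-oxo-13,14,15,16,17-pentanorlabdane-12,19-dioic acid (9α-H), via ene-keto diacid 2 (not isolated)
Conditions: O3, CH2Cl2–MeOH, −78 °C; then Zn, AcOH, −78 → 50 °C
Reagents that add atoms: ozone, [O-][O+]=O
Why: Ozonolysis of the electron-rich phenol ring cleaves C12–C13 and C8–C14 while the resulting electron-poor C9=C11 of the ene-keto acid is spared, and zinc in acetic acid then reduces the peroxides and this activated alkene (dissolving-metal conjugate reduction), C9 settling α to the ketone in the equatorial, natural 9α-H arrangement.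

**Step 2**
Reactants: 3 keto diacid
Product: 4 dimethyl 8-oxo-13,14,15,16,17-pentanorlabdane-12,19-dioate
Conditions: MeI, K2CO3, DMF, rt
Reagents that add atoms: iodomethane, CI
Why: Carboxylate O-alkylation (SN2 on iodomethane) esterifies both acids regardless of the hindrance at C4, and the mild base leaves C9 at its thermodynamic configuration.

**Step 3**
Reactants: 4 keto diester
Product: 5 dimethyl 13,14,15,16-tetranorlabd-8(17)-ene-12,19-dioate
Conditions: Ph3PCH3Br, KHMDS, THF, 0 °C → rt
Reagents that add atoms: methyltriphenylphosphonium bromide (as its ylide), C[P+](c1ccccc1)(c1ccccc1)c1ccccc1.[Br-]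
Why: Wittig methylenation of the C8 ketone with the non-stabilised ylide, to which esters are inert, and the epimerisable C9 remains in its more stable equatorial configuration.

**Step 4**
Reactants: 5 methylene diester
Product: 6 methyl 12-oxo-13,14,15,16-tetranorlabd-8(17)-en-19-oate
Conditions: DIBAL-H (1.05 equiv), CH2Cl2, −78 °C; Rochelle salt
Reagents that add atoms: none
Why: Partial DIBAL-H reduction of an ester to the aldehyde through the aluminium hemiacetal that is stable at −78 °C, the unhindered C12 ester reacting while the axial, neopentyl C19 ester does not.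

**Step 5**
Reactants: 6 aldehyde
Product: 7 methyl (12E)-14-oxo-15-norlabda-8(17),12-dien-19-oate
Conditions: Ph3P=C(Me)CHO, toluene, 90 °C
Reagents that add atoms: 2-(triphenylphosphoranylidene)propanal, CC(C=O)=P(c1ccccc1)(c1ccccc1)c1ccccc1
Why: Wittig olefination with a stabilised formyl ylide, which should give the (E)-2-methyl enal because oxaphosphetane formation is reversible and the trans arrangement is preferred.

**Step 6**
Reactants: 7 enal
Product: 8 methyl (12E,14R)-14-hydroxy-14-(prop-2-enyl)-15-norlabda-8(17),12-dien-19-oate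
Conditions: allylSnBu3, (R)-BINOL (20 mol %), Ti(OiPr)4 (10 mol %), 4 Å MS, CH2Cl2, −20 °C
Reagents that add atoms: allyltributylstannane, C=CC[Sn](CCCC)(CCCC)CCCC
Why: Keck asymmetric allylation, in which the (R)-BINOL–titanium complex activates the enal and directs allyl transfer to its Re face, so that C14 is set as R under catalyst control (the resident stereocentres are remote).

**Step 7**
Reactants: 8 homoallylic alcohol; 9 acryloyl chloride
Product: 10 (14R)-acrylate of 8
Conditions: Et3N, DMAP (cat.), CH2Cl2, 0 °C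
Reagents that add atoms: none
Why: DMAP-catalysed acylation of the secondary allylic alcohol by the acid chloride (nucleophilic acyl substitution), which does not touch the stereocentre.

**Step 8**
Reactants: 10 acrylate
Product: 11 (6R)-6-[(2E)-4-Lab-but-2-en-2-yl]-5,6-dihydro-2H-pyran-2-one
Conditions: Grubbs II (5 mol %), CH2Cl2 (5 mM), 40 °C
Reagents that add atoms: none
Why: Ring-closing metathesis, in which the ruthenium carbene loads on the monosubstituted allyl terminus and closes onto the acrylate to give the six-membered unsaturated lactone, the trisubstituted and 1,1-disubstituted alkenes being too hindered to compete.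

**Step 9**
Reactants: 11 dihydropyranone
Product: 12 (4S,6R)-4-[3-(tert-butyldimethylsilyloxy)propyl]-6-[(2E)-4-Lab-but-2-en-2-yl]tetrahydro-2H-pyran-2-one
Conditions: TBSO(CH2)3MgBr (preformed from the bromide), CuBr·SMe2 (20 mol %), THF, −78 → −40 °C; aq NH4Cl
Reagents that add atoms: [3-(tert-butyldimethylsilyloxy)propyl]magnesium bromide, CC(C)(C)[Si](C)(C)OCCC[Mg]Br
Why: Copper-catalysed conjugate addition of the Grignard reagent to the unsaturated δ-lactone, where axial attack anti to the C14 alkenyl group sets C5′ trans to it.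

**Step 10**
Reactants: 12 lactone; 13 4-iodobut-1-ene
Product: 14 (3R,4S,6R)-3-(but-3-enyl) derivative of 12
Conditions: LDA, THF, −78 °C; then 13, HMPA, −78 → −30 °C
Reagents that add atoms: none
Why: SN2 alkylation of the lithium lactone enolate by the primary iodide, which should enter anti to the C5′ chain, although the configuration of C4′ is of no consequence because this centre becomes planar in the next step.

**Step 11**
Reactants: 14 butenyl lactone
Product: 17 (1S,2R,6S)-1-(but-3-enyl)-6-[3-(tert-butyldimethylsilyloxy)propyl]-2-(Lab-methyl)-3-methylcyclohex-3-ene-1-carboxylic acid, via silyl ketene acetal 15 (not isolated), via silyl ester 16 (not isolated)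
Conditions: LDA, THF, −78 °C; TMSCl–Et3N; then toluene, 100 °C; then H2O–MeOH
Reagents that add atoms: chlorotrimethylsilane, C[Si](C)(C)Cl (its atoms stay in 15 and 16 only)
Why: Ireland–Claisen rearrangement of the lactone silyl ketene acetal, in which the ring enforces a boat transition state and C4′ bonds to C12 on the face from which the C14–O bond departs, so that C14 (R) and the E alkene fix C12 and the quaternary C4′ (carboxyl cis to the C12 and C5′ substituents, butenyl trans) while C5′ is carried through unchanged.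

**Step 12**
Reactants: 17 cyclohexene acid
Product: 18 methyl ester of 17
Conditions: MeI, K2CO3, DMF, rt
Reagents that add atoms: iodomethane, CI
Why: SN2 O-methylation of the hindered carboxylate, an esterification that needs no attack at the crowded carbonyl carbon and no acid.

**Step 13**
Reactants: 18 silyl ether ester
Product: 19 primary alcohol (C8′–OH) of 18
Conditions: TBAF, AcOH, THF, rt
Reagents that add atoms: none
Why: Fluoride-induced cleavage of the primary silyl ether (Si–F bond formation), buffered with acetic acid so that the liberated alkoxide does not attack the C4′ ester.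

**Step 14**
Reactants: 19 alcohol
Product: 20 C8′ aldehyde
Conditions: DMP, NaHCO3, CH2Cl2, 0 °C → rt
Reagents that add atoms: none
Why: Dess–Martin oxidation of the primary alcohol to the aldehyde under buffered, non-acidic conditions that leave the three alkenes untouched.

**Step 15**
Reactants: 20 aldehyde
Product: 21 C8′ vinyl carbinol (both C8′ epimers)
Conditions: vinylMgBr, THF, −78 °C
Reagents that add atoms: vinylmagnesium bromide, C=C[Mg]Br
Why: Grignard 1,2-addition to the aldehyde at −78 °C, where the two hindered methyl esters do not react, the new carbinol centre being formed without control and removed in the next step.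

**Step 16**
Reactants: 21 vinyl carbinol
Product: 22 vinyl ketone (dienone)
Conditions: DMP, NaHCO3, CH2Cl2, 0 °C
Reagents that add atoms: none
Why: Dess–Martin oxidation of the allylic alcohol to the vinyl ketone, which is used at once because such enones polymerise readily.

**Step 17**
Reactants: 22 dienone
Product: 23 (4′S,5′S,12R)-Z-cyclononenone diester (cyclohexene-fused, trans ring junction)
Conditions: Hoveyda–Grubbs II (10 mol %), toluene (1 mM), 80 °C
Reagents that add atoms: none
Why: Ring-closing metathesis at high dilution, in which the carbene forms at the unhindered butenyl terminus and closes onto the vinyl ketone, the two chains being held close by the quaternary C4′ and the ring junction, and only the Z enone is geometrically possible in a nine-membered ring.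

**Step 18**
Reactants: 23 Z-cyclononenone diester; 24 isobutylene
Product: 26 (1′R,4′S,5′S,9′S,12R)-C8′ ketone of the target dimethyl ester, via cis-fused cycloadduct 25 (not isolated)
Conditions: hν (350 nm, Pyrex), isobutylene (large excess)/CH2Cl2, −70 °C; then DBU (cat.), CH2Cl2, rt
Reagents that add atoms: none
Why: Proposed new method: the intermolecular enone–alkene [2+2] photocycloaddition is established for five- to seven-membered cyclic enones (closest known case: a cyclohex-2-enone with isobutylene giving the head-to-tail adduct, followed by base equilibration of the ring fusion), but a Z-cyclonon-2-enone has not been shown to undergo it, because its excited state can also decay by twisting to the E isomer. The reasoning is that n→π* excitation and intersystem crossing give a twisted triplet that behaves as a 1,2-biradical; in nearly neat alkene it should be trapped by bonding of C9′ to the CH2 terminus of isobutylene (C10′), which leaves the best pair of radicals (secondary at C1′, tertiary at C11′), and any E-enone formed at −70 °C is returned to the Z isomer by further irradiation. The cyclobutane then closes by spin inversion and radical recombination C1′–C11′ (stepwise, non-concerted closure of a 1,4-biradical), the alternative first bond C1′–CH2 leading to the head-to-head isomer and being disfavoured by the polarity of the excited enone as in the six-ring case. C1′ is set in this closure by the conformation of the trans-fused 6/9 ring system, which turns one face of the enone towards the ring interior and leaves the outer face open; this face is expected, not assured, to give 1′R. C9′ is controlled thermodynamically, not photochemically: DBU enolises the ketone towards C9′ and equilibrates cis-fused 25 to the trans-fused bicyclo[7.2.0]undecan-2-one 26, the more stable junction of a four- to a nine-membered ring. The step needs head-to-tail regiochemistry, the C1′ face selectivity just named, and chemoselectivity for the enone over the three isolated alkenes, the last secured by irradiating at 350 nm, where only the enone absorbs, and by the large excess of isobutylene, which should outrun any transannular reaction.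

**Step 19**
Reactants: 26 ketone
Product: 27 dimethyl ester of the target
Conditions: Ph3PCH3Br, KHMDS, THF, 0 → 50 °C
Reagents that add atoms: methyltriphenylphosphonium bromide (as its ylide), C[P+](c1ccccc1)(c1ccccc1)c1ccccc1.[Br-]
Why: Wittig methylenation of the C8′ ketone with the non-stabilised ylide, the base-labile C9′ centre already having its thermodynamic trans-fused configuration so that it cannot be eroded.

**Step 20**
Reactants: 27 dimethyl ester
Product: 28 CNP0330729.1 (diacid)
Conditions: n-PrSLi, HMPA, rt; then 1 M HCl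
Reagents that add atoms: none
Why: SN2 demethylation, in which the soft thiolate attacks the two ester methyl groups (unhindered even though both carbonyl groups are), and mild acidification should give the diacid without isomerising the exocyclic alkenes.

**Compound list**

1 | (+)-podocarpic acid (12-hydroxypodocarpa-8,11,13-trien-19-oic acid) | C[C@]12CCC[C@]([C@@H]1CCC3=C2C=C(C=C3)O)(C)C(=O)O | starting material
2 | (9(11)Z)-8-oxo-13,14,15,16,17-pentanorlabd-9(11)-ene-12,19-dioic acid (ring-C seco ene-keto diacid, in equilibrium with its hydroxybutenolide) | OC(=O)/C=C1\C(=O)CC[C@@H]2[C@]1(C)CCC[C@]2(C)C(=O)O | intermediate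
3 | 8-oxo-13,14,15,16,17-pentanorlabdane-12,19-dioic acid (9α-H) | OC(=O)C[C@H]1C(=O)CC[C@@H]2[C@]1(C)CCC[C@]2(C)C(=O)O | intermediate
4 | dimethyl 8-oxo-13,14,15,16,17-pentanorlabdane-12,19-dioate | COC(=O)C[C@H]1C(=O)CC[C@@H]2[C@]1(C)CCC[C@]2(C)C(=O)OC | intermediate
5 | dimethyl 13,14,15,16-tetranorlabd-8(17)-ene-12,19-dioate | COC(=O)C[C@H]1C(=C)CC[C@@H]2[C@]1(C)CCC[C@]2(C)C(=O)OC | intermediate
6 | methyl 12-oxo-13,14,15,16-tetranorlabd-8(17)-en-19-oate | O=CC[C@H]1C(=C)CC[C@@H]2[C@]1(C)CCC[C@]2(C)C(=O)OC | intermediate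
7 | methyl (12E)-14-oxo-15-norlabda-8(17),12-dien-19-oate | O=C/C(C)=C/C[C@H]1C(=C)CC[C@@H]2[C@]1(C)CCC[C@]2(C)C(=O)OC | intermediate
8 | methyl (12E,14R)-14-hydroxy-14-(prop-2-enyl)-15-norlabda-8(17),12-dien-19-oate | C=CC[C@@H](O)/C(C)=C/C[C@H]1C(=C)CC[C@@H]2[C@]1(C)CCC[C@]2(C)C(=O)OC | intermediate
9 | acryloyl chloride | C=CC(=O)Cl | starting material
10 | (14R)-acrylate of 8 | C=CC[C@@H](OC(=O)C=C)/C(C)=C/C[C@H]1C(=C)CC[C@@H]2[C@]1(C)CCC[C@]2(C)C(=O)OC | intermediate
11 | (6R)-6-[(2E)-4-Lab-but-2-en-2-yl]-5,6-dihydro-2H-pyran-2-one | O=C1C=CC[C@@H](O1)/C(C)=C/C[C@H]2C(=C)CC[C@@H]3[C@]2(C)CCC[C@]3(C)C(=O)OC | intermediate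
12 | (4S,6R)-4-[3-(tert-butyldimethylsilyloxy)propyl]-6-[(2E)-4-Lab-but-2-en-2-yl]tetrahydro-2H-pyran-2-one (4,6-trans) | O=C1C[C@@H](CCCO[Si](C)(C)C(C)(C)C)C[C@@H](O1)/C(C)=C/C[C@H]2C(=C)CC[C@@H]3[C@]2(C)CCC[C@]3(C)C(=O)OC | intermediate
13 | 4-iodobut-1-ene | C=CCCI | starting material
14 | (3R,4S,6R)-3-(but-3-enyl)-4-[3-(tert-butyldimethylsilyloxy)propyl]-6-[(2E)-4-Lab-but-2-en-2-yl]tetrahydro-2H-pyran-2-one | O=C1[C@H](CCC=C)[C@@H](CCCO[Si](C)(C)C(C)(C)C)C[C@@H](O1)/C(C)=C/C[C@H]2C(=C)CC[C@@H]3[C@]2(C)CCC[C@]3(C)C(=O)OC | intermediate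
15 | trimethylsilyl ketene acetal of 14 (2-trimethylsilyloxy-3,4-dihydro-2H-pyran, C4′=C double bond) | C[Si](C)(C)OC1=C(CCC=C)[C@@H](CCCO[Si](C)(C)C(C)(C)C)C[C@@H](O1)/C(C)=C/C[C@H]2C(=C)CC[C@@H]3[C@]2(C)CCC[C@]3(C)C(=O)OC | intermediate
16 | trimethylsilyl ester of 17 | CC(C)(C)[Si](C)(C)OCCC[C@H]1CC=C(C)[C@@H](C[C@H]2C(=C)CC[C@@H]3[C@]2(C)CCC[C@]3(C)C(=O)OC)[C@]1(C(=O)O[Si](C)(C)C)CCC=C | intermediate
17 | (1S,2R,6S)-1-(but-3-enyl)-6-[3-(tert-butyldimethylsilyloxy)propyl]-2-(Lab-methyl)-3-methylcyclohex-3-ene-1-carboxylic acid (CO2H cis to the C2 and C6 substituents) | CC(C)(C)[Si](C)(C)OCCC[C@H]1CC=C(C)[C@@H](C[C@H]2C(=C)CC[C@@H]3[C@]2(C)CCC[C@]3(C)C(=O)OC)[C@]1(C(=O)O)CCC=C | intermediate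
18 | methyl ester of 17 | CC(C)(C)[Si](C)(C)OCCC[C@H]1CC=C(C)[C@@H](C[C@H]2C(=C)CC[C@@H]3[C@]2(C)CCC[C@]3(C)C(=O)OC)[C@]1(C(=O)OC)CCC=C | intermediate
19 | methyl (1S,2R,6S)-1-(but-3-enyl)-6-(3-hydroxypropyl)-2-(Lab-methyl)-3-methylcyclohex-3-ene-1-carboxylate | OCCC[C@H]1CC=C(C)[C@@H](C[C@H]2C(=C)CC[C@@H]3[C@]2(C)CCC[C@]3(C)C(=O)OC)[C@]1(C(=O)OC)CCC=C | intermediate
20 | methyl (1S,2R,6S)-1-(but-3-enyl)-2-(Lab-methyl)-3-methyl-6-(3-oxopropyl)cyclohex-3-ene-1-carboxylate | O=CCC[C@H]1CC=C(C)[C@@H](C[C@H]2C(=C)CC[C@@H]3[C@]2(C)CCC[C@]3(C)C(=O)OC)[C@]1(C(=O)OC)CCC=C | intermediate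
21 | methyl (1S,2R,6S)-1-(but-3-enyl)-6-(3-hydroxypent-4-enyl)-2-(Lab-methyl)-3-methylcyclohex-3-ene-1-carboxylate (C8′ epimers) | C=CC(O)CC[C@H]1CC=C(C)[C@@H](C[C@H]2C(=C)CC[C@@H]3[C@]2(C)CCC[C@]3(C)C(=O)OC)[C@]1(C(=O)OC)CCC=C | intermediate
22 | methyl (1S,2R,6S)-1-(but-3-enyl)-2-(Lab-methyl)-3-methyl-6-(3-oxopent-4-enyl)cyclohex-3-ene-1-carboxylate | C=CC(=O)CC[C@H]1CC=C(C)[C@@H](C[C@H]2C(=C)CC[C@@H]3[C@]2(C)CCC[C@]3(C)C(=O)OC)[C@]1(C(=O)OC)CCC=C | intermediate
23 | (4′S,5′S,12R)-Z-cyclononenone diester: cyclohexene trans-fused at C4′–C5′ to a cyclonon-2-enone (C8′=O, C9′=C1′ Z), CO2Me on C4′, Lab-methyl on C12 | C1C[C@H]2CC=C(C)[C@@H](C[C@H]3C(=C)CC[C@@H]4[C@]3(C)CCC[C@]4(C)C(=O)OC)[C@]2(C(=O)OC)CC/C=C\C1=O | intermediate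
24 | isobutylene | C=C(C)C | starting material
25 | cis-fused cycloadduct (9′R epimer of 26, H-1′ and H-9′ cis) | O=C1CC[C@H]2CC=C(C)[C@@H](C[C@H]3C(=C)CC[C@@H]4[C@]3(C)CCC[C@]4(C)C(=O)OC)[C@]2(C(=O)OC)CC[C@@H]2[C@H]1CC2(C)C | intermediate
26 | (1′R,4′S,5′S,9′S,12R)-C8′ ketone of the target dimethyl ester (trans-fused 2,2-dimethylcyclobutane) | O=C1CC[C@H]2CC=C(C)[C@@H](C[C@H]3C(=C)CC[C@@H]4[C@]3(C)CCC[C@]4(C)C(=O)OC)[C@]2(C(=O)OC)CC[C@@H]2[C@@H]1CC2(C)C | intermediate
27 | dimethyl ester of CNP0330729.1 | C=C1CC[C@H]2CC=C(C)[C@@H](C[C@H]3C(=C)CC[C@@H]4[C@]3(C)CCC[C@]4(C)C(=O)OC)[C@]2(C(=O)OC)CC[C@@H]2[C@@H]1CC2(C)C | intermediate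
28 | CNP0330729.1 | C=C1CC[C@H]2CC=C(C)[C@@H](C[C@H]3C(=C)CC[C@@H]4[C@]3(C)CCC[C@]4(C)C(=O)O)[C@]2(C(=O)O)CC[C@@H]2[C@@H]1CC2(C)C | target

Total step count: 20
Longest linear sequence: 20 steps (1 → 28)

**Steps most likely to fail**

Step 18 (key step, proposed new method). The triplet of the nine-membered enone may relax by twisting to the E isomer faster than isobutylene traps it, and the 1,4-biradical may close on either face of C1′ or revert, so conversion, regiochemistry and C1′ face selectivity are all uncertain. The fallback uses known polar chemistry; it sets out from 23 and comes back at 26. A silyl-transfer Mukaiyama–Michael addition of the tert-butyldimethylsilyl ketene S,O-acetal of S-ethyl 2-methylpropanethioate (a reagent prepared beforehand; TBSOTf cat., CH2Cl2, −78 °C) forms C1′–C11′ and leaves the C8′–C9′ silyl enol ether thioester F1. LiBH4 (THF, 0 °C) reduces only the thioester and gives the neopentyl alcohol F2, whose CH2OH carbon is C10′. TsCl–pyridine gives the tosylate F3. Anhydrous fluoride (TASF or TBAF, THF) then releases the C8′ enolate regiospecifically, and intramolecular alkylation (4-exo-tet) closes C9′–C10′; after equilibration of C9′ this gives 26. Because the β-carbon is bonded first by a nucleophile, the gem-dimethyl carbon can only end on C1′.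

Step 17. Medium-ring strain may make ring closure slower than intermolecular metathesis, so that oligomers form, and the carbene may stall as a chelate on the ketone. The fallback closes the C8′–C9′ bond instead, by an intramolecular Nozaki–Hiyama–Kishi reaction; it sets out from 12 and comes back at 23. Alkylation of the enolate of 12 with allyl bromide gives the allyl lactone F4. Ireland–Claisen rearrangement as in step 11, through the silyl ketene acetal F5 and the silyl ester F6, gives the allyl cyclohexene acid F7, and MeI/K2CO3 gives its methyl ester F8. Disiamylborane followed by sodium perborate hydroborates only the monosubstituted alkene and gives the C1′ primary alcohol F9, which is kept neutral and oxidised at once with Dess–Martin periodinane to the C1′ aldehyde F10. Stork–Zhao olefination (Ph3P=CHI, THF–HMPA, −78 °C) gives the (Z)-vinyl iodide F11 (C1′=C9′). TBAF/AcOH frees the C8′ alcohol F12 and Dess–Martin oxidation gives the iodo aldehyde F13. CrCl2 with catalytic NiCl2 (DMSO–THF, high dilution) then forms C8′–C9′ and gives the cyclic (Z)-allylic alcohol F14 as C8′ epimers, and Dess–Martin oxidation gives 23.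

Step 10. The homoallylic iodide may undergo E2 elimination to butadiene faster than it alkylates the hindered lactone enolate, which would return 12. The fallback installs the chain in two stages; it sets out from 12 and comes back at 14. Allyl bromide, which alkylates fast and cannot eliminate in this way, gives the allyl lactone F4. Disiamylborane/sodium perborate converts its monosubstituted alkene into the 3-hydroxypropyl lactone F15, Dess–Martin oxidation gives the aldehyde lactone F16, and Wittig methylenation (Ph3P=CH2, THF, −78 → 0 °C) gives 14.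

**Further compounds**

F1 | step 18 | C8′–C9′ tert-butyldimethylsilyl enol ether of 23 carrying the S-ethyl 2-methylpropanethioate unit on C1′ | C1C[C@H]2CC=C(C)[C@@H](C[C@H]3C(=C)CC[C@@H]4[C@]3(C)CCC[C@]4(C)C(=O)OC)[C@]2(C(=O)OC)CC[C@@H](C(C)(C)C(=O)SCC)/C=C1/O[Si](C)(C)C(C)(C)C
F2 | step 18 | neopentyl alcohol from F1 (C10′–OH, silyl enol ether kept) | C1C[C@H]2CC=C(C)[C@@H](C[C@H]3C(=C)CC[C@@H]4[C@]3(C)CCC[C@]4(C)C(=O)OC)[C@]2(C(=O)OC)CC[C@@H](C(C)(C)CO)/C=C1/O[Si](C)(C)C(C)(C)C
F3 | step 18 | tosylate of F2 | C1C[C@H]2CC=C(C)[C@@H](C[C@H]3C(=C)CC[C@@H]4[C@]3(C)CCC[C@]4(C)C(=O)OC)[C@]2(C(=O)OC)CC[C@@H](C(C)(C)COS(=O)(=O)c5ccc(C)cc5)/C=C1/O[Si](C)(C)C(C)(C)C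
F4 | step 17 | (3R,4S,6R)-3-allyl lactone (allyl analogue of 14) | O=C1[C@H](CC=C)[C@@H](CCCO[Si](C)(C)C(C)(C)C)C[C@@H](O1)/C(C)=C/C[C@H]2C(=C)CC[C@@H]3[C@]2(C)CCC[C@]3(C)C(=O)OC
F5 | step 17 | trimethylsilyl ketene acetal of F4 | C[Si](C)(C)OC1=C(CC=C)[C@@H](CCCO[Si](C)(C)C(C)(C)C)C[C@@H](O1)/C(C)=C/C[C@H]2C(=C)CC[C@@H]3[C@]2(C)CCC[C@]3(C)C(=O)OC
F6 | step 17 | trimethylsilyl ester of F7 | CC(C)(C)[Si](C)(C)OCCC[C@H]1CC=C(C)[C@@H](C[C@H]2C(=C)CC[C@@H]3[C@]2(C)CCC[C@]3(C)C(=O)OC)[C@]1(C(=O)O[Si](C)(C)C)CC=C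
F7 | step 17 | allyl cyclohexene acid (allyl analogue of 17) | CC(C)(C)[Si](C)(C)OCCC[C@H]1CC=C(C)[C@@H](C[C@H]2C(=C)CC[C@@H]3[C@]2(C)CCC[C@]3(C)C(=O)OC)[C@]1(C(=O)O)CC=C
F8 | step 17 | methyl ester of F7 | CC(C)(C)[Si](C)(C)OCCC[C@H]1CC=C(C)[C@@H](C[C@H]2C(=C)CC[C@@H]3[C@]2(C)CCC[C@]3(C)C(=O)OC)[C@]1(C(=O)OC)CC=C
F9 | step 17 | C1′ primary alcohol (3-hydroxypropyl on C4′) | CC(C)(C)[Si](C)(C)OCCC[C@H]1CC=C(C)[C@@H](C[C@H]2C(=C)CC[C@@H]3[C@]2(C)CCC[C@]3(C)C(=O)OC)[C@]1(C(=O)OC)CCCO
F10 | step 17 | C1′ aldehyde (3-oxopropyl on C4′) | CC(C)(C)[Si](C)(C)OCCC[C@H]1CC=C(C)[C@@H](C[C@H]2C(=C)CC[C@@H]3[C@]2(C)CCC[C@]3(C)C(=O)OC)[C@]1(C(=O)OC)CCC=O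
F11 | step 17 | (Z)-vinyl iodide ((3Z)-4-iodobut-3-enyl on C4′) | CC(C)(C)[Si](C)(C)OCCC[C@H]1CC=C(C)[C@@H](C[C@H]2C(=C)CC[C@@H]3[C@]2(C)CCC[C@]3(C)C(=O)OC)[C@]1(C(=O)OC)CC/C=C\I
F12 | step 17 | C8′ alcohol of the (Z)-vinyl iodide | OCCC[C@H]1CC=C(C)[C@@H](C[C@H]2C(=C)CC[C@@H]3[C@]2(C)CCC[C@]3(C)C(=O)OC)[C@]1(C(=O)OC)CC/C=C\I
F13 | step 17 | C8′ aldehyde of the (Z)-vinyl iodide | O=CCC[C@H]1CC=C(C)[C@@H](C[C@H]2C(=C)CC[C@@H]3[C@]2(C)CCC[C@]3(C)C(=O)OC)[C@]1(C(=O)OC)CC/C=C\I
F14 | step 17 | cyclic (Z)-allylic alcohol (C8′–OH analogue of 23, C8′ epimers) | C1C[C@H]2CC=C(C)[C@@H](C[C@H]3C(=C)CC[C@@H]4[C@]3(C)CCC[C@]4(C)C(=O)OC)[C@]2(C(=O)OC)CC/C=C\C1O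
F15 | step 10 | (3R,4S,6R)-3-(3-hydroxypropyl) lactone | O=C1[C@H](CCCO)[C@@H](CCCO[Si](C)(C)C(C)(C)C)C[C@@H](O1)/C(C)=C/C[C@H]2C(=C)CC[C@@H]3[C@]2(C)CCC[C@]3(C)C(=O)OC
F16 | step 10 | (3R,4S,6R)-3-(3-oxopropyl) lactone | O=C1[C@H](CCC=O)[C@@H](CCCO[Si](C)(C)C(C)(C)C)C[C@@H](O1)/C(C)=C/C[C@H]2C(=C)CC[C@@H]3[C@]2(C)CCC[C@]3(C)C(=O)OC
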